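**Plan**

1. Numbering used below: C1 (methyl on C2), C2=C3, C4 (Me = C5), C6, C7 (Me = C8), C9–C11, cyclohexene C12, C13=C14 (CO2H = C15), C16 (Me = C17), C18, spiro C19, then O20, C21(=O), C22, C23(OH), C24(=O).
2. Cuts: C22–C24 (Dieckmann) and O20–C21 (acylketene lactonisation); C2–C23 (CO insertion into a Z-vinyl iodide) and C2=C3 (iodo-Wittig); C10=C11 (Wittig, then reduced); C12–C13 and C18–C19 of the cyclohexene together in one [4+2] step.
3. Enabling feature: on the C12–C19 edge of the six-membered ring, C11 and C24 are cis, so both can sit in one butenolide (C24 as lactone carbonyl, C11 as menthyl acetal carbon). C14, para to C19, is sp2, so C13–C14–C16–C18 can come from a 2-silyloxybutadiene.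
4. Forward order: the cyclohexene ring is made first, fused to a temporary lactone, and C19–OH, C16–Me and the C13=C14 ester are set on this bicycle. The lactone is then opened to C11–CHO and C24–CO2Me, the C3–C10 chain is joined, a 14-membered β-keto lactone is closed, and Dieckmann cyclisation contracts it to the tetronate and the 13-membered carbocycle.
5. Stereochemistry: C12 and C19 from the d-menthyloxy acetal (anti addition, cis fusion); C19–O from hydroxylation of the cis-fused lactone enolate; C16 from hydroxyl-directed hydrogenation; C4 and C7 from lipase desymmetrisation of a meso diol; Z-C2=C3 from a Stork–Zhao iodide.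

Key step: step 2

Assumption: (5S)-5-(d-menthyloxy)-2(5H)-furanone 3 and meso-2,4-dimethylglutaric anhydride 16 are taken as catalogue compounds (otherwise each is one or two known operations from furfural and (+)-menthol, or from 2,4-dimethylglutaric acid).
Remark: the target is drawn as one enol tautomer of the 3-acyltetronic acid; the last step gives the tautomeric system, of which the drawn form is one representation.
Abbreviation: TBS = tert-butyldimethylsilyl.

**Step 1**
Reactants: 1 but-3-en-2-one (methyl vinyl ketone)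
Product: 2 2-(tert-butyldimethylsilyloxy)buta-1,3-diene
Conditions: TBSOTf, Et3N, Et2O, 0 °C
Reagents that add atoms: tert-butyldimethylsilyl triflate, CC(C)(C)[Si](C)(C)OS(=O)(=O)C(F)(F)F
Why: Soft enolisation of the methyl ketone and O-silylation (silyl enol ether formation) should give the cross-conjugated 2-silyloxydiene; no stereocentre is formed.

**Step 2**
Reactants: 2 2-(tert-butyldimethylsilyloxy)buta-1,3-diene; 3 (5S)-5-[(1S,2R,5S)-menthyloxy]furan-2(5H)-one
Product: 4 (3S,3aS,7aR)-5-(tert-butyldimethylsilyloxy)-3-[(1S,2R,5S)-menthyloxy]-3a,4,7,7a-tetrahydro-2-benzofuran-1(3H)-one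
Conditions: toluene, 110 °C, sealed tube, 2 in excess
Reagents that add atoms: none
Why: This is a thermal Diels–Alder reaction of normal electron demand (concerted [4+2]), in which the diene termini C13 and C18 bond to the butenolide carbons C12 (β) and C19 (α); the closest known reaction type is the addition of simple and 2-silyloxy dienes to 5-alkoxy-2(5H)-furanones. The six-membered carbocycle is closed by suprafacial cycloaddition across the endocyclic C12=C19 bond, so it is necessarily cis-fused to the lactone, which puts C11 and C24 on the same face as the target requires; endo or exo orientation has no stereochemical consequence because the diene termini are unsubstituted. The diene should add to the face of the butenolide opposite the menthyloxy group on the acetal carbon C11, so the (S)-acetal fixes the absolute configuration of C12 and of C19 (which still carries H here). The step needs regioselectivity, and the silyloxy group secures it: the larger HOMO coefficient at C13 (the CH2 next to the silyloxy carbon) pairs with the lactone β-carbon C12, so the enol ether ends at C14=C16, para to C19. The adduct keeps three helpers for later use or removal: the lactone ring, the menthyl acetal (a masked C11 aldehyde) and the regiodefined silyl enol ether.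

**Step 3**
Reactants: 4 Diels–Alder adduct
Product: 6 (3S,3aS,7aS)-5-(tert-butyldimethylsilyloxy)-7a-hydroxy-3-[(1S,2R,5S)-menthyloxy]-3a,4,7,7a-tetrahydro-2-benzofuran-1(3H)-one, via potassium enolate 5 (not isolated)
Conditions: KN(SiMe3)2, THF, −78 °C; 2-(phenylsulfonyl)-3-phenyloxaziridine, −78 °C; aq. NH4Cl
Reagents that add atoms: 2-(phenylsulfonyl)-3-phenyloxaziridine, O=S(=O)(N1OC1c1ccccc1)c1ccccc1
Why: Davis oxidation of the lactone enolate (electrophilic α-hydroxylation): H-19 is the only acidic proton, the silyl enol ether is inert to the amide base, and oxygen should enter trans to the adjacent C12–C13 bond so that the ring fusion stays cis, which sets C19–O trans to C11.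

**Step 4**
Reactants: 6 hydroxy lactone
Product: 9 (3S,3aS,7aS)-7a-hydroxy-3-[(1S,2R,5S)-menthyloxy]-6-methylidenehexahydro-2-benzofuran-1,5-dione, via Mannich base 7 (not isolated), via trimethylammonium iodide 8 (not isolated)
Conditions: Me2N=CH2+ I−, CH2Cl2, rt; MeI, rt; DBU, 0 °C
Reagents that add atoms: N,N-dimethylmethyleneiminium iodide, C=[N+](C)C.[I-]
Why: Mannich reaction of the silyl enol ether with Eschenmoser's salt can occur only at C16 because the cycloaddition fixed the enol ether as C14=C16, and quaternisation followed by E1cB elimination gives the exocyclic enone (α-methylenation) that carries C17.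

**Step 5**
Reactants: 9 exocyclic enone
Product: 10 (3S,3aS,6S,7aS)-7a-hydroxy-3-[(1S,2R,5S)-menthyloxy]-6-methylhexahydro-2-benzofuran-1,5-dione
Conditions: H2 (1 atm), [Ir(cod)(PCy3)(py)]PF6 (cat.), CH2Cl2, rt
Reagents that add atoms: none
Why: Hydroxyl-directed homogeneous hydrogenation: the C19 hydroxyl binds the iridium catalyst and H2 should be delivered to C16=C17 from the hydroxyl-bearing (also convex) face of the cis-fused bicycle, which places the C16 methyl cis to C24 and C11.

**Step 6**
Reactants: 10 hydroxy ketone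
Product: 11 (3S,3aS,6S,7aS)-7a-(tert-butyldimethylsilyloxy)-3-[(1S,2R,5S)-menthyloxy]-6-methylhexahydro-2-benzofuran-1,5-dione
Conditions: TBSOTf, 2,6-lutidine, CH2Cl2, −78 to −20 °C
Reagents that add atoms: tert-butyldimethylsilyl triflate, CC(C)(C)[Si](C)(C)OS(=O)(=O)C(F)(F)F
Why: Silyl ether protection of the tertiary alcohol with the silyl triflate at low temperature, where 2,6-lutidine should not enolise the ketone, so the C16 stereocentre is untouched.

**Step 7**
Reactants: 11 silyl ether ketone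
Product: 13 (3S,3aS,6S,7aS)-7a-(tert-butyldimethylsilyloxy)-3-[(1S,2R,5S)-menthyloxy]-6-methyl-1-oxo-1,3,3a,6,7,7a-hexahydro-2-benzofuran-5-yl trifluoromethanesulfonate, via potassium enolate 12 (not isolated)
Conditions: KN(SiMe3)2, THF, −78 °C (ketone added to base); PhNTf2, −78 °C; aq. NH4Cl
Reagents that add atoms: N-phenylbis(trifluoromethanesulfonimide), O=S(=O)(N(c1ccccc1)S(=O)(=O)C(F)(F)F)C(F)(F)F
Why: Kinetic deprotonation by the bulky amide should remove a proton from the CH2 carbon C13 and not from the methine C16, and O-triflation of that enolate (enol triflate formation) fixes the double bond at C13=C14 without touching C16.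

**Step 8**
Reactants: 13 enol triflate
Product: 15 methyl (1S,2S,5S)-1-(tert-butyldimethylsilyloxy)-2-formyl-5-methyl-4-(trifluoromethylsulfonyloxy)cyclohex-3-ene-1-carboxylate, via lactol pseudo-acid 14 (not isolated)
Conditions: CF3CO2H/H2O/THF, rt; then Me3SiCHN2, MeOH/toluene, 0 °C
Reagents that add atoms: water, O; trimethylsilyldiazomethane, C[Si](C)(C)C=[N+]=[N-]
Why: Acid hydrolysis of the acylal-type menthyl acetal releases the auxiliary and gives the lactol, whose open carboxylic acid tautomer is O-methylated by the diazoalkane to the normal methyl ester with the C11 aldehyde free; no base is present, so C12 should not epimerise.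

**Step 9**
Reactants: 16 meso-2,4-dimethylglutaric anhydride [(3R,5S)-3,5-dimethyloxane-2,6-dione]
Product: 17 meso-2,4-dimethylpentane-1,5-diol
Conditions: LiAlH4, THF, 0 °C to reflux
Reagents that add atoms: none
Why: Hydride reduction of both anhydride carbonyls (LiAlH4 reduction) gives the meso diol without touching the two stereocentres.

**Step 10**
Reactants: 17 meso diol
Product: 18 (2R,4S)-5-acetoxy-2,4-dimethylpentan-1-ol
Conditions: Pseudomonas fluorescens lipase, vinyl acetate, rt
Reagents that add atoms: vinyl acetate, C=COC(C)=O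
Why: Lipase-catalysed transesterification (enzymatic desymmetrisation of a meso diol) acetylates one enantiotopic CH2OH and so fixes C4 and C7 in absolute terms; if the lipase should prefer the other arm, the same iodide 21 follows by running steps 13, 12 and 11 in that order.

**Step 11**
Reactants: 18 monoacetate
Product: 19 (2S,4R)-5-(tert-butyldimethylsilyloxy)-2,4-dimethylpentyl acetate
Conditions: TBSCl, imidazole, CH2Cl2, rt
Reagents that add atoms: tert-butyldimethylsilyl chloride, CC(C)(C)[Si](C)(C)Cl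
Why: Silyl ether formation on the free primary alcohol protects the C3 oxygen.

**Step 12**
Reactants: 19 silyl ether acetate
Product: 20 (2S,4R)-5-(tert-butyldimethylsilyloxy)-2,4-dimethylpentan-1-ol
Conditions: K2CO3 (cat.), MeOH, 0 °C to rt
Reagents that add atoms: none
Why: Base-catalysed transesterification (methanolysis) removes the acetate and leaves the silyl ether.

**Step 13**
Reactants: 20 alcohol
Product: 21 tert-butyl{[(2R,4S)-5-iodo-2,4-dimethylpentyl]oxy}dimethylsilane
Conditions: I2, PPh3, imidazole, CH2Cl2, 0 °C to rt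
Reagents that add atoms: iodine, II
Why: Appel-type iodination converts the primary alcohol to the iodide by SN2 at C9, so C7 is not involved.

**Step 14**
Reactants: 21 iodide
Product: 22 [(3S,5R)-6-(tert-butyldimethylsilyloxy)-3,5-dimethylhexyl]triphenylphosphonium iodide
Conditions: Ph3PCH3Br, n-BuLi, THF, 0 °C; then 21, 0 °C to rt
Reagents that add atoms: methyltriphenylphosphonium bromide, C[P+](c1ccccc1)(c1ccccc1)c1ccccc1.[Br-]
Why: C-Alkylation of methylenetriphenylphosphorane by the primary iodide (ylide alkylation) adds C10 and gives the homologous phosphonium salt in one operation.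

**Step 15**
Reactants: 15 aldehyde ester; 22 phosphonium iodide
Product: 24 methyl (1S,2S,5S)-1-(tert-butyldimethylsilyloxy)-2-[(1Z,4R,6R)-7-(tert-butyldimethylsilyloxy)-4,6-dimethylhept-1-en-1-yl]-5-methyl-4-(trifluoromethylsulfonyloxy)cyclohex-3-ene-1-carboxylate, via phosphorus ylide 23 (not isolated)
Conditions: NaN(SiMe3)2, THF, −78 °C; then 15, −78 to 0 °C
Reagents that add atoms: none
Why: Wittig olefination with the non-stabilised ylide joins the halves at C10=C11 (mainly Z, which does not matter because this bond is reduced later) and should be faster than enolisation of the α-branched aldehyde or attack on the hindered ester.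

**Step 16**
Reactants: 24 enol triflate
Product: 25 1-methyl 4-[2-(trimethylsilyl)ethyl] (1S,2S,5S)-1-(tert-butyldimethylsilyloxy)-2-[(1Z,4R,6R)-7-(tert-butyldimethylsilyloxy)-4,6-dimethylhept-1-en-1-yl]-5-methylcyclohex-3-ene-1,4-dicarboxylate
Conditions: CO (1 atm), Me3SiCH2CH2OH, Pd(OAc)2 (cat.), PPh3, Et3N, DMF, 60 °C
Reagents that add atoms: carbon monoxide, [C-]#[O+]; 2-(trimethylsilyl)ethanol, C[Si](C)(C)CCO
Why: Palladium-catalysed alkoxycarbonylation of the enol triflate (oxidative addition, CO insertion, alcoholysis) installs C15 as a fluoride-labile ester with the double bond fixed at C13=C14.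

**Step 17**
Reactants: 25 diene diester
Product: 26 1-methyl 4-[2-(trimethylsilyl)ethyl] (1S,2S,5S)-1-(tert-butyldimethylsilyloxy)-2-[(4R,6R)-7-(tert-butyldimethylsilyloxy)-4,6-dimethylheptyl]-5-methylcyclohex-3-ene-1,4-dicarboxylate
Conditions: H2 (1 atm), RhCl(PPh3)3 (cat.), benzene, rt
Reagents that add atoms: none
Why: Chemoselective homogeneous hydrogenation with RhCl(PPh3)3 should reduce the unhindered cis-disubstituted C10=C11 bond and leave the trisubstituted, conjugated C13=C14 bond.

**Step 18**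
Reactants: 26 bis-silyl ether
Product: 27 1-methyl 4-[2-(trimethylsilyl)ethyl] (1S,2S,5S)-1-hydroxy-2-[(4R,6R)-7-hydroxy-4,6-dimethylheptyl]-5-methylcyclohex-3-ene-1,4-dicarboxylate
Conditions: HF·pyridine, pyridine, THF, 0 °C to rt
Reagents that add atoms: none
Why: Desilylation with buffered HF·pyridine should cleave both silyl ethers, while the 2-(trimethylsilyl)ethyl ester, which needs unbuffered fluoride ion, should survive.

**Step 19**
Reactants: 27 diol
Product: 28 1-methyl 4-[2-(trimethylsilyl)ethyl] (1S,2S,5S)-2-[(4R,6R)-4,6-dimethyl-7-oxoheptyl]-1-hydroxy-5-methylcyclohex-3-ene-1,4-dicarboxylate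
Conditions: Dess–Martin periodinane, NaHCO3, CH2Cl2, 0 °C to rt
Reagents that add atoms: none
Why: Dess–Martin oxidation converts the primary alcohol to the C3 aldehyde under buffered, non-epimerising conditions, and the tertiary alcohol cannot be oxidised.

**Step 20**
Reactants: 28 aldehyde
Product: 29 1-methyl 4-[2-(trimethylsilyl)ethyl] (1S,2S,5S)-1-hydroxy-2-[(4R,6R,7Z)-8-iodo-4,6-dimethylnon-7-en-1-yl]-5-methylcyclohex-3-ene-1,4-dicarboxylate
Conditions: Ph3PEtI, n-BuLi, THF; I2, −78 °C; NaN(SiMe3)2, −78 °C; then 28, −78 to −20 °C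
Reagents that add atoms: ethyltriphenylphosphonium iodide, CC[P+](c1ccccc1)(c1ccccc1)c1ccccc1.[I-]; iodine, II
Why: Stork–Zhao olefination (Wittig reaction of the α-iodo ylide) should give the Z-2-iodo-2-alkene under kinetic control, which places iodine cis to C4 as the Z-C2=C3 bond of the target needs.

**Step 21**
Reactants: 29 Z-vinyl iodide
Product: 30 1-methyl 4-[2-(trimethylsilyl)ethyl] (1S,2S,5S)-2-[(4R,6R,7Z)-8-carboxy-4,6-dimethylnon-7-en-1-yl]-1-hydroxy-5-methylcyclohex-3-ene-1,4-dicarboxylate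
Conditions: CO (1 atm), H2O, Pd(OAc)2 (cat.), PPh3, Et3N, DMF, 40 °C; aq. acid work-up
Reagents that add atoms: carbon monoxide, [C-]#[O+]; water, O
Why: Palladium-catalysed hydroxycarbonylation of the vinyl iodide proceeds with retention of the double-bond geometry, so C23 should enter cis to C4.

**Step 22**
Reactants: 30 Z-enoic acid
Product: 33 macrolactone (14-membered β-keto lactone: O20–C21 ester of the C19 hydroxyl; Z-C2=C3; C24 methyl ester; C15 2-(trimethylsilyl)ethyl ester), via acyl Meldrum's acid 31 (not isolated), via acylketene 32 (not isolated)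
Conditions: Meldrum's acid, DCC, DMAP, CH2Cl2, 0 °C to rt; aq. HCl wash; then toluene (high dilution), 100 °C
Reagents that add atoms: Meldrum's acid, CC1(C)OC(=O)CC(=O)O1
Why: C-Acylation of Meldrum's acid by the carbodiimide-activated acid, then thermal loss of acetone and CO2 to the acylketene, which the tertiary C19 hydroxyl should trap at high dilution (acylketene macrolactonisation); no stereocentre is touched.

**Step 23**
Reactants: 33 macrolactone
Product: 35 target, via the target's 2-(trimethylsilyl)ethyl ester 34 (not isolated)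
Conditions: Bu4NF (excess), THF, rt; aq. HCl
Reagents that add atoms: none
Why: Fluoride serves as the base for the Dieckmann (Lacey–Dieckmann) cyclisation of C22 onto the C24 methyl ester, which forms the tetronic acid and contracts the lactone to the 13-membered carbocycle, and it also cleaves the 2-(trimethylsilyl)ethyl ester by β-elimination; no stereocentre is touched.

**Compound list**

1 | but-3-en-2-one (methyl vinyl ketone) | CC(=O)C=C | starting material
2 | 2-(tert-butyldimethylsilyloxy)buta-1,3-diene | C=CC(=C)O[Si](C)(C)C(C)(C)C | intermediate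
3 | (5S)-5-[(1S,2R,5S)-menthyloxy]furan-2(5H)-one | CC(C)[C@H]1CC[C@H](C)C[C@@H]1O[C@@H]1C=CC(=O)O1 | starting material
4 | (3S,3aS,7aR)-5-(tert-butyldimethylsilyloxy)-3-[(1S,2R,5S)-menthyloxy]-3a,4,7,7a-tetrahydro-2-benzofuran-1(3H)-one (cis-fused; C1 = C24, C3 = C11, C3a = C12, C7a = C19) | O=C1O[C@H](O[C@H]3C[C@@H](C)CC[C@@H]3C(C)C)[C@H]2CC(O[Si](C)(C)C(C)(C)C)=CC[C@@H]12 | intermediate
5 | potassium enolate of 4 (C19=C24–OK) | [K+].[O-]C=1O[C@H](O[C@H]3C[C@@H](C)CC[C@@H]3C(C)C)[C@H]2CC(O[Si](C)(C)C(C)(C)C)=CCC=12 | intermediate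
6 | (3S,3aS,7aS)-5-(tert-butyldimethylsilyloxy)-7a-hydroxy-3-[(1S,2R,5S)-menthyloxy]-3a,4,7,7a-tetrahydro-2-benzofuran-1(3H)-one | O=C1O[C@H](O[C@H]3C[C@@H](C)CC[C@@H]3C(C)C)[C@H]2CC(O[Si](C)(C)C(C)(C)C)=CC[C@@]12O | intermediate
7 | Mannich base: 6-[(dimethylamino)methyl]-7a-hydroxy-3-menthyloxyhexahydro-2-benzofuran-1,5-dione (C16 epimers, other centres as in 6) | O=C1O[C@H](O[C@H]3C[C@@H](C)CC[C@@H]3C(C)C)[C@H]2CC(=O)C(CN(C)C)C[C@@]12O | intermediate
8 | trimethylammonium iodide of 7 | [I-].O=C1O[C@H](O[C@H]3C[C@@H](C)CC[C@@H]3C(C)C)[C@H]2CC(=O)C(C[N+](C)(C)C)C[C@@]12O | intermediate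
9 | (3S,3aS,7aS)-7a-hydroxy-3-[(1S,2R,5S)-menthyloxy]-6-methylidenehexahydro-2-benzofuran-1,5-dione | O=C1O[C@H](O[C@H]3C[C@@H](C)CC[C@@H]3C(C)C)[C@H]2CC(=O)C(=C)C[C@@]12O | intermediate
10 | (3S,3aS,6S,7aS)-7a-hydroxy-3-[(1S,2R,5S)-menthyloxy]-6-methylhexahydro-2-benzofuran-1,5-dione | O=C1O[C@H](O[C@H]3C[C@@H](C)CC[C@@H]3C(C)C)[C@H]2CC(=O)[C@@H](C)C[C@@]12O | intermediate
11 | (3S,3aS,6S,7aS)-7a-(tert-butyldimethylsilyloxy)-3-[(1S,2R,5S)-menthyloxy]-6-methylhexahydro-2-benzofuran-1,5-dione | O=C1O[C@H](O[C@H]3C[C@@H](C)CC[C@@H]3C(C)C)[C@H]2CC(=O)[C@@H](C)C[C@@]12O[Si](C)(C)C(C)(C)C | intermediate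
12 | potassium C13=C14 enolate of 11 | [K+].O=C1O[C@H](O[C@H]3C[C@@H](C)CC[C@@H]3C(C)C)[C@H]2C=C([O-])[C@@H](C)C[C@@]12O[Si](C)(C)C(C)(C)C | intermediate
13 | (3S,3aS,6S,7aS)-7a-(tert-butyldimethylsilyloxy)-3-[(1S,2R,5S)-menthyloxy]-6-methyl-1-oxo-1,3,3a,6,7,7a-hexahydro-2-benzofuran-5-yl trifluoromethanesulfonate | O=C1O[C@H](O[C@H]3C[C@@H](C)CC[C@@H]3C(C)C)[C@H]2C=C(OS(=O)(=O)C(F)(F)F)[C@@H](C)C[C@@]12O[Si](C)(C)C(C)(C)C | intermediate
14 | lactol pseudo-acid: 13 with OH in place of menthyloxy at C11 (both anomers) | O=C1OC(O)[C@H]2C=C(OS(=O)(=O)C(F)(F)F)[C@@H](C)C[C@@]12O[Si](C)(C)C(C)(C)C | intermediate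
15 | methyl (1S,2S,5S)-1-(tert-butyldimethylsilyloxy)-2-formyl-5-methyl-4-(trifluoromethylsulfonyloxy)cyclohex-3-ene-1-carboxylate (formyl and methyl cis to the ester) | O=C[C@H]1C=C(OS(=O)(=O)C(F)(F)F)[C@@H](C)C[C@@]1(O[Si](C)(C)C(C)(C)C)C(=O)OC | intermediate
16 | meso-2,4-dimethylglutaric anhydride [(3R,5S)-3,5-dimethyloxane-2,6-dione] | C[C@H]1C[C@@H](C)C(=O)OC1=O | starting material
17 | meso-2,4-dimethylpentane-1,5-diol | OC[C@H](C)C[C@H](C)CO | intermediate
18 | (2R,4S)-5-acetoxy-2,4-dimethylpentan-1-ol | OC[C@H](C)C[C@H](C)COC(C)=O | intermediate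
19 | (2S,4R)-5-(tert-butyldimethylsilyloxy)-2,4-dimethylpentyl acetate | CC(C)(C)[Si](C)(C)OC[C@H](C)C[C@H](C)COC(C)=O | intermediate
20 | (2S,4R)-5-(tert-butyldimethylsilyloxy)-2,4-dimethylpentan-1-ol | CC(C)(C)[Si](C)(C)OC[C@H](C)C[C@H](C)CO | intermediate
21 | tert-butyl{[(2R,4S)-5-iodo-2,4-dimethylpentyl]oxy}dimethylsilane | CC(C)(C)[Si](C)(C)OC[C@H](C)C[C@H](C)CI | intermediate
22 | [(3S,5R)-6-(tert-butyldimethylsilyloxy)-3,5-dimethylhexyl]triphenylphosphonium iodide | CC(C)(C)[Si](C)(C)OC[C@H](C)C[C@H](C)CC[P+](c1ccccc1)(c1ccccc1)c1ccccc1.[I-] | intermediate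
23 | phosphorus ylide of 22 | CC(C)(C)[Si](C)(C)OC[C@H](C)C[C@H](C)CC=P(c1ccccc1)(c1ccccc1)c1ccccc1 | intermediate
24 | methyl (1S,2S,5S)-1-(tert-butyldimethylsilyloxy)-2-[(1Z,4R,6R)-7-(tert-butyldimethylsilyloxy)-4,6-dimethylhept-1-en-1-yl]-5-methyl-4-(trifluoromethylsulfonyloxy)cyclohex-3-ene-1-carboxylate | CC(C)(C)[Si](C)(C)OC[C@H](C)C[C@H](C)C/C=C\[C@H]1C=C(OS(=O)(=O)C(F)(F)F)[C@@H](C)C[C@@]1(O[Si](C)(C)C(C)(C)C)C(=O)OC | intermediate
25 | 1-methyl 4-[2-(trimethylsilyl)ethyl] (1S,2S,5S)-1-(tert-butyldimethylsilyloxy)-2-[(1Z,4R,6R)-7-(tert-butyldimethylsilyloxy)-4,6-dimethylhept-1-en-1-yl]-5-methylcyclohex-3-ene-1,4-dicarboxylate | CC(C)(C)[Si](C)(C)OC[C@H](C)C[C@H](C)C/C=C\[C@H]1C=C(C(=O)OCC[Si](C)(C)C)[C@@H](C)C[C@@]1(O[Si](C)(C)C(C)(C)C)C(=O)OC | intermediate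
26 | 1-methyl 4-[2-(trimethylsilyl)ethyl] (1S,2S,5S)-1-(tert-butyldimethylsilyloxy)-2-[(4R,6R)-7-(tert-butyldimethylsilyloxy)-4,6-dimethylheptyl]-5-methylcyclohex-3-ene-1,4-dicarboxylate | CC(C)(C)[Si](C)(C)OC[C@H](C)C[C@H](C)CCC[C@H]1C=C(C(=O)OCC[Si](C)(C)C)[C@@H](C)C[C@@]1(O[Si](C)(C)C(C)(C)C)C(=O)OC | intermediate
27 | 1-methyl 4-[2-(trimethylsilyl)ethyl] (1S,2S,5S)-1-hydroxy-2-[(4R,6R)-7-hydroxy-4,6-dimethylheptyl]-5-methylcyclohex-3-ene-1,4-dicarboxylate | OC[C@H](C)C[C@H](C)CCC[C@H]1C=C(C(=O)OCC[Si](C)(C)C)[C@@H](C)C[C@@]1(O)C(=O)OC | intermediate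
28 | 1-methyl 4-[2-(trimethylsilyl)ethyl] (1S,2S,5S)-2-[(4R,6R)-4,6-dimethyl-7-oxoheptyl]-1-hydroxy-5-methylcyclohex-3-ene-1,4-dicarboxylate | O=C[C@H](C)C[C@H](C)CCC[C@H]1C=C(C(=O)OCC[Si](C)(C)C)[C@@H](C)C[C@@]1(O)C(=O)OC | intermediate
29 | 1-methyl 4-[2-(trimethylsilyl)ethyl] (1S,2S,5S)-1-hydroxy-2-[(4R,6R,7Z)-8-iodo-4,6-dimethylnon-7-en-1-yl]-5-methylcyclohex-3-ene-1,4-dicarboxylate | I/C(C)=C\[C@H](C)C[C@H](C)CCC[C@H]1C=C(C(=O)OCC[Si](C)(C)C)[C@@H](C)C[C@@]1(O)C(=O)OC | intermediate
30 | 1-methyl 4-[2-(trimethylsilyl)ethyl] (1S,2S,5S)-2-[(4R,6R,7Z)-8-carboxy-4,6-dimethylnon-7-en-1-yl]-1-hydroxy-5-methylcyclohex-3-ene-1,4-dicarboxylate | OC(=O)/C(C)=C\[C@H](C)C[C@H](C)CCC[C@H]1C=C(C(=O)OCC[Si](C)(C)C)[C@@H](C)C[C@@]1(O)C(=O)OC | intermediate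
31 | acyl Meldrum's acid of 30 (C23 bound to C5 of 2,2-dimethyl-1,3-dioxane-4,6-dione) | CC1(C)OC(=O)C(C(=O)O1)C(=O)/C(C)=C\[C@H](C)C[C@H](C)CCC[C@H]2C=C(C(=O)OCC[Si](C)(C)C)[C@@H](C)C[C@@]2(O)C(=O)OC | intermediate
32 | acylketene from 31 (O=C21=C22H–C23(=O)–) | O=C=CC(=O)/C(C)=C\[C@H](C)C[C@H](C)CCC[C@H]1C=C(C(=O)OCC[Si](C)(C)C)[C@@H](C)C[C@@]1(O)C(=O)OC | intermediate
33 | macrolactone: 14-membered β-keto lactone (O20–C21 ester of the C19 hydroxyl; Z-C2=C3; C24 methyl ester; C15 2-(trimethylsilyl)ethyl ester) | CC1=C/[C@H](C)C[C@H](C)CCC[C@H]2C=C(C(=O)OCC[Si](C)(C)C)[C@@H](C)C[C@@]2(OC(=O)CC\1=O)C(=O)OC | intermediate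
34 | 2-(trimethylsilyl)ethyl ester of the target | CC1=C/[C@H](C)C[C@H](C)CCC[C@H]2C=C(C(=O)OCC[Si](C)(C)C)[C@@H](C)C[C@]23OC(=O)\C(=C\1O)C3=O | intermediate
35 | target | CC1=C/[C@H](C)C[C@H](C)CCC[C@H]2C=C(C(=O)O)[C@@H](C)C[C@]23OC(=O)\C(=C\1O)C3=O | target

**Step count and risks**

Total step count: 23. Longest linear sequence: 17 steps (steps 1–8 and 15–23, counted from 1).

Most likely to fail, first: step 3. The oxidant must approach the enolate from the face that also carries the menthyloxy group, so facial selectivity may be poor or the oxidation slow. The fallback brings the oxygen in with the dienophile. It sets out from 3: catalytic OsO4 with N-methylmorpholine N-oxide should dihydroxylate the butenolide anti to the menthyloxy group to the cis-diol F1. Ac2O and pyridine give the diacetate F2, and DBU removes the β-acetate by E1cB elimination to give the 3-acetoxy butenolide F3. Diels–Alder reaction of F3 with 2, under the same face and regiochemistry rules but at higher temperature or pressure, gives the acetoxy adduct F4, which carries C19–O from the cycloaddition itself. Ammonia in methanol at low temperature cleaves the tertiary acetate, and the route is rejoined at 6.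

Second: step 20. The iodo-olefination may give low Z selectivity or low conversion next to a free tertiary alcohol. The fallback sets out from 28 and uses a phosphonate olefination instead. Still–Gennari reaction with methyl 2-[bis(2,2,2-trifluoroethoxy)phosphoryl]propanoate, KN(SiMe3)2 and 18-crown-6 in THF at −78 °C should give the Z-enoate F5. Me3SnOH in 1,2-dichloroethane at 80 °C should then hydrolyse this unhindered methyl ester while sparing the methyl ester on the quaternary carbon and the silylethyl ester. The route is rejoined at 30, and step 21 is bypassed.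

Third: step 22. Trapping of the acylketene by the hindered tertiary alcohol may be slow, with ketene dimerisation or Z to E isomerisation of the enone competing. The fallback closes the large ring by C22–C23 bond formation instead. It sets out from 29: Pd(PPh3)4, CO and Bu3SnH should formylate the vinyl iodide with retention to the Z-enal F6. Bromoacetyl bromide and pyridine acylate the tertiary alcohol to the bromoacetate F7. SmI2 in THF at high dilution should effect an intramolecular Reformatsky addition to the β-hydroxy lactone F8, and Dess–Martin oxidation gives 33, where the route is rejoined (steps 21 and 22 are bypassed).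

**Further compounds**

F1 | step 3 | cis-3,4-dihydroxy-5-[(1S,2R,5S)-menthyloxy]dihydrofuran-2(3H)-one (both hydroxyls trans to the menthyloxy group) | O=C1O[C@H](O[C@H]2C[C@@H](C)CC[C@@H]2C(C)C)[C@@H](O)[C@H]1O
F2 | step 3 | diacetate of F1 | O=C1O[C@H](O[C@H]2C[C@@H](C)CC[C@@H]2C(C)C)[C@@H](OC(C)=O)[C@H]1OC(C)=O
F3 | step 3 | (5S)-3-acetoxy-5-[(1S,2R,5S)-menthyloxy]furan-2(5H)-one | CC(=O)OC1=C[C@@H](O[C@H]2C[C@@H](C)CC[C@@H]2C(C)C)OC1=O
F4 | step 3 | 7a-acetate of 6 | O=C1O[C@H](O[C@H]3C[C@@H](C)CC[C@@H]3C(C)C)[C@H]2CC(O[Si](C)(C)C(C)(C)C)=CC[C@@]12OC(C)=O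
F5 | step 20 | methyl Z-enoate: methyl ester of the C23 acid of 30 | COC(=O)/C(C)=C\[C@H](C)C[C@H](C)CCC[C@H]1C=C(C(=O)OCC[Si](C)(C)C)[C@@H](C)C[C@@]1(O)C(=O)OC
F6 | step 22 | Z-enal: 29 with CHO in place of iodine | O=C/C(C)=C\[C@H](C)C[C@H](C)CCC[C@H]1C=C(C(=O)OCC[Si](C)(C)C)[C@@H](C)C[C@@]1(O)C(=O)OC
F7 | step 22 | bromoacetate of F6 at the C19 oxygen | O=C/C(C)=C\[C@H](C)C[C@H](C)CCC[C@H]1C=C(C(=O)OCC[Si](C)(C)C)[C@@H](C)C[C@@]1(OC(=O)CBr)C(=O)OC
F8 | step 22 | β-hydroxy macrolactone: 33 with C23 as carbinol (both epimers) | CC1=C/[C@H](C)C[C@H](C)CCC[C@H]2C=C(C(=O)OCC[Si](C)(C)C)[C@@H](C)C[C@@]2(OC(=O)CC\1O)C(=O)OC
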